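**Numbering and faces.** Daucane numbering is used throughout: C1 is the methyl-bearing quaternary fusion carbon, C2 and C3 the five-ring methylenes, C4 the isopropyl carbinol, C5 the fusion CH, C6 the acyloxy carbon, C7 a CH2, C8=C9 the alkene (methyl on C8), C10 a CH2. The face of the C1 methyl is called β.

## The problem

The target is the 4-hydroxybenzoate of a daucane diol: a cyclopentane trans-fused to a cycloheptene, with four contiguous stereocentres, (1R,4S,5S,6R). Relative to the β methyl on C1, the C4 hydroxyl and H-5 are α and the C6 oxygen is β. C1 is quaternary, cannot be corrected later and must be set absolutely. Its control over the rest is uneven. While C5 is planar, the C1 methyl and the C10 methylene flank a C4=C5 alkene almost symmetrically, so C1 cannot be trusted to set C4. Once C5 is sp3 and the fusion is trans, the axial methyl and the isopropyl group both cover the β face of a C6 ketone, so C1 (with C4) can set C6. The weak points are the tertiary β-hydroxy ketone array (retro-aldol, dehydration), the C8=C9 alkene, which is β,γ to any C6 carbonyl and can slip into conjugation, the skipped cycloheptadienones on the way (isomerisation, aromatisation to a tropone), and the free phenol. The feature that opens the route is in the seven-membered ring: with C5 removed, C6, C1, C10, C9, C8 and C7 carry O, CH3, H, H, CH3 and H, which is the substitution pattern of 2,5-dimethylanisole. Birch reduction leaves exactly the C8=C9 alkene and an enol ether C6=C1 into which C5 can be inserted as a carbene carbon.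

## Retrosynthesis

**Ester.** The C6–O acyl bond of **23** is cut to diol **18** and 4-[(tert-butyldimethylsilyl)oxy]benzoic acid **21** (from **19** via **20**), with silyl ester **22** as the penultimate compound. Only the secondary hydroxyl of **18** can be acylated, so no protection of the diol is needed. The phenol is masked as a silyl ether because fluoride removes it without touching the benzoate or the alkene.

**C6–H.** Diol **18** is traced to β-hydroxy ketone **17**. In the trans-fused bicycle the β face of the carbonyl is covered by the C1 methyl and the isopropyl group, so a small hydride should enter from the α face and give the 6β alcohol. This is preferred over carrying a C6 alcohol through, because the ketone is needed for the next cut.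

**C5–O.** **17** is traced to the α-epoxy ketone **16**. Reductive cleavage of the Cα–O bond puts the hydroxyl on C4 and a hydrogen on C5, exactly the pattern wanted. The forward reaction must protonate the enolate at C5 from the α face.

**Epoxide and its relay.** **16** comes from epoxy alcohol **15**, this from allylic alcohol **14**, and this from dienone **13**. Direct alkaline peroxide epoxidation of **13** would be two steps shorter, but it needs base next to the C7 methylene and leaves the facial choice to C1, which is weak at this stage. A catalyst-controlled reduction to the (6S)-carbinol, followed by hydroxyl-directed epoxidation, fixes the α epoxide by reagent control. The carbinol is then oxidised back.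

**C4–C5.** The five-membered ring of **13** is opened at the enone to the 1,6-diketone **12**, released from ketal **11**. Aldol condensation is the simplest closure and brings the isopropyl group in with the electrophile. The forward step must not move the C8=C9 alkene.

**C1–C2.** **11** is cut at the quaternary centre to dienone **6** and Grignard reagent **10**, made from chloro ketal **9**, from β-chloro ketone **8**, from isobutyryl chloride **7**. A β-methyl cycloheptenone is a known substrate class for copper-catalysed asymmetric conjugate addition, and the second alkene of **6** is not conjugated. The forward step must deliver the (R) centre.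

**C5 insertion.** **6** comes from bromodienone **5** by removal of bromine. **5** is cut at C5–C6 and C5–C1 to 1-methoxy-2,5-dimethylcyclohexa-1,4-diene **2** and bromoform **3**, through dibromocyclopropane **4**. **2** is the Birch product of 2,5-dimethylanisole **1**. This cut turns a seven-membered ring problem into an aromatic substitution pattern that can be bought.

## Roads not taken

**Alternative 1:** The cut is C1–C5 of the five-membered ring, made by C–H insertion. The isopropyl ketone A2, reachable from (S)-citronellol A3 (silylation, ozonolysis, isopropyl Grignard addition, oxidation), would be treated with a lithiated silyldiazomethane. The resulting alkylidene carbene at C5 inserts into the tertiary C1–H bond with retention and gives cyclopentene A1.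
- Merits: C1 comes from the chiral pool with no catalyst to tune, and insertion with retention is dependable. In this respect the road is safer than step 6 of the chosen plan.
- Weak points: A1 holds only the five-membered ring. C6, C7 and C8 with its methyl must still be attached and a seven-membered ring closed onto C5, an alkene carbon next to the quaternary centre. C4–OH, H-5 and C6–O all remain to be set.
- Comparison: the chosen plan has the seven-membered ring, with its methyl, oxygen and alkene in place, two steps after an aromatic starting material, and closes the small ring by an aldol. It pays for this by relying on asymmetric catalysis for C1.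

**Alternative 2:** The cut is C1–C2, made by ring expansion. 1-Isopropenylcyclobutanol A5 would be treated with an electrophilic bromine source and a chiral phosphoric acid. Bromination at the alkene terminus (C10) triggers a 1,2-shift of a ring CH2 to C1 and gives ketone A4.
- Merits: a catalytic, enantioselective route to C1 from a trivial precursor, without organometallic reagents. In this respect it equals or betters the chosen plan.
- Weak points: the functional groups map badly. The carbonyl of A4 sits on C5, which in the target is a methine carrying C6. C4 is a bare methylene that would need both isopropyl and hydroxyl. C10 carries a neopentyl bromide, a poor electrophile. Four carbons of the seven-membered ring are missing.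
- Comparison: in the chosen plan, once C1 is set, one aldol delivers C4 with its isopropyl group and C6 already oxygenated.

**Alternative 3:** The cut is C1–C5 and C9–C10 at once. Enyne A7 would be treated with a cationic monovalent rhodium catalyst of the [Rh(cod)2]BF4 and triarylphosphine type. A 1,2-shift of the pivalate from C7 to C6 generates the five-carbon partner, which adds across the tethered C1=C10 alkene in a (5+2) sense and gives A6.
- Merits: both rings and all fifteen skeletal carbons in one step, with the C4 and C6 oxygens in place. In ring construction this road is clearly shorter than the chosen plan.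
- Weak points: A7 needs an enantioenriched tertiary propargylic ether flanked by isopropyl and an alkyl chain, which is hard to make selectively. The quaternary C1 must form from a 1,1-disubstituted alkene under control of C4 across the forming ring. The diene of A6 lies at C5=C6 and C7=C8, so after ester cleavage the alkene is conjugated and must be moved to C8=C9, and H-5 must still be set.
- Comparison: against the convergence, the chosen plan has the alkene in its final position from the Birch step, sets C1 by a reaction with close precedent, and sets each later centre in a separate step.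

Key step: step 2

Assumption: the configuration is read from the line notation as (1R,4S,5S,6R), i.e. trans fusion, 4-OH and H-5 α, 6-O β. The sense of induction of the chiral ligand in step 6 is assigned by analogy with simpler β-methyl enones, and the antipodal ligand is used if the first run shows the opposite sense.

## Steps

Step 1
Reactants: 1 2,5-dimethylanisole
Product: 2 1-methoxy-2,5-dimethylcyclohexa-1,4-diene
Conditions: Li, NH3 (l), t-BuOH, THF, −78 → −33 °C; NH4Cl
Reagents that add atoms: none
Why: Birch reduction of an anisole; two electrons and two protons are added so that the methoxy and both methyl groups stay on sp2 carbons, giving the unconjugated diene with the enol ether C6=C1 and the future C8=C9 alkene; no stereocentre is formed.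

Step 2
Reactants: 2 1-methoxy-2,5-dimethylcyclohexa-1,4-diene; 3 bromoform
Product: 5 2-bromo-3,6-dimethylcyclohepta-2,5-dien-1-one, via dibromocyclopropane 4 (not isolated)
Conditions: CHBr3 (1.1 equiv), KOt-Bu, pentane, −30 → 0 °C; cold filtration; then AgNO3, acetone/H2O, 0 → 20 °C, dark
Reagents that add atoms: bromoform (3), BrC(Br)Br; water, O
Why: KOt-Bu deprotonates bromoform and α-elimination gives singlet dibromocarbene, which adds in a concerted cheletropic [2+1] step to the enol ether alkene of 2 and so forms C5–C6 and C5–C1 in the three-membered ring of 4. Silver ion then removes the endo bromide while the C6–C1 bond shared by the two rings opens by disrotatory two-electron electrocyclic ring opening (Woodward–Hoffmann–DePuy rule), so the seven-membered ring arises by one-carbon ring expansion and not by a cyclisation. The 2-bromoallyl cation is an oxocarbenium ion at C6; water adds, methanol leaves, and 5 results. The closest known reaction type is dihalocarbene addition to Birch-derived 1-methoxycyclohexa-1,4-dienes with ring expansion to 2-halocycloheptadienones, the first half of the classical tropone synthesis. No stereocentre is formed, since the two centres of 4 are lost on opening. The step needs addition at the enol ether alkene and not at C8=C9: the methoxy group makes the tetrasubstituted alkene the more nucleophilic one, only its adduct can ionise to an oxygen-stabilised cation, and one equivalent of carbene limits double addition. The opening is run cold and without base, because enolisation of 5 followed by loss of HBr would aromatise the ring.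

Step 3
Reactants: 5 2-bromo-3,6-dimethylcyclohepta-2,5-dien-1-one
Product: 6 3,6-dimethylcyclohepta-2,5-dien-1-one
Conditions: Bu3SnH (1.05 equiv, slow addition), Pd(PPh3)4 (3 mol %), THF, 0 → 20 °C
Reagents that add atoms: none
Why: Palladium-catalysed hydrodehalogenation of a vinyl bromide with a tin hydride: zerovalent palladium inserts into the activated α-bromoenone C–Br bond, hydride is transferred from tin and reductive elimination gives the C–H bond; the neutral medium avoids enolisation of the skipped dienone and slow hydride addition limits conjugate reduction.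

Step 4
Reactants: 7 isobutyryl chloride
Product: 8 1-chloro-4-methylpentan-3-one
Conditions: ethylene (1 atm), AlCl3, CH2Cl2, 0 °C
Reagents that add atoms: ethylene, C=C
Why: Friedel–Crafts-type acylation of an alkene (Darzens–Nenitzescu reaction): the acylium ion adds to ethylene and chloride captures the β-cation, giving the β-chloro ketone.

Step 5
Reactants: 8 1-chloro-4-methylpentan-3-one
Product: 9 2-(2-chloroethyl)-5,5-dimethyl-2-(propan-2-yl)-1,3-dioxane
Conditions: 2,2-dimethylpropane-1,3-diol, HC(OEt)3, TsOH·H2O (cat.), CH2Cl2, 20 °C
Reagents that add atoms: 2,2-dimethylpropane-1,3-diol, OCC(C)(C)CO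
Why: Acid-catalysed ketalisation with an orthoformate as water scavenger at room temperature, so that HCl is not eliminated; the six-membered ketal is chosen because its γ-magnesio derivative is stable and does not fragment.

Step 6
Reactants: 6 3,6-dimethylcyclohepta-2,5-dien-1-one; 9 2-(2-chloroethyl)-5,5-dimethyl-2-(propan-2-yl)-1,3-dioxane
Product: 11 (6R)-6-{2-[5,5-dimethyl-2-(propan-2-yl)-1,3-dioxan-2-yl]ethyl}-3,6-dimethylcyclohept-3-en-1-one, via Grignard reagent 10 (not isolated)
Conditions: Mg, BrCH2CH2Br (cat.), THF, 40 °C; then 6, Cu(OTf)2 (4 mol %), chiral N-mesityl-N′-(1-hydroxy-4-methylpentan-2-yl)imidazolinium PF6 salt (5 mol %, antipode giving R), Et2O, −30 → 0 °C; aq NH4Cl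
Reagents that add atoms: none
Why: Copper-catalysed asymmetric conjugate addition of a Grignard reagent to a β-methyl cyclic enone under NHC ligation, a known route to all-carbon quaternary centres in six- and seven-membered rings; the chiral NHC–copper species transfers the alkyl group to one face of the enone and so sets C1 as R, while the unconjugated C8=C9 alkene takes no part and the ketal survives.

Step 7
Reactants: 11 (6R)-6-{2-[5,5-dimethyl-2-(propan-2-yl)-1,3-dioxan-2-yl]ethyl}-3,6-dimethylcyclohept-3-en-1-one
Product: 13 (8aR)-6,8a-dimethyl-3-(propan-2-yl)-2,5,8,8a-tetrahydroazulen-4(1H)-one, via diketone 12 (not isolated)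
Conditions: 2 M HCl, THF, 20 °C; then KOH, MeOH, 20 °C, stopped when 12 is consumed
Reagents that add atoms: none
Why: Ketal hydrolysis followed by intramolecular aldol condensation of a 1,6-diketone: the C5 enolate attacks the isopropyl ketone (5-exo closure of C4–C5) and the aldol loses water by E1cB to the acylcyclopentene, whereas attack of C3 on C6 gives a bridged aldol that cannot dehydrate and reverts; C8=C9 should survive because the dienolate is protonated kinetically at C7 and, in a seven-membered ring, conjugation offers little gain; C1 is untouched.

Step 8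
Reactants: 13 (8aR)-6,8a-dimethyl-3-(propan-2-yl)-2,5,8,8a-tetrahydroazulen-4(1H)-one
Product: 14 (4S,8aR)-6,8a-dimethyl-3-(propan-2-yl)-1,2,4,5,8,8a-hexahydroazulen-4-ol
Conditions: (R)-2-methyl-CBS-oxazaborolidine (0.3 equiv), catecholborane, toluene, −78 °C
Reagents that add atoms: none
Why: Corey–Bakshi–Shibata reduction under catalyst control: the tetrasubstituted alkenyl carbon C5 acts as the large and the C7 methylene as the small substituent, so the (R)-catalyst should give the (6S)-carbinol with 1,2-selectivity; catecholborane does not hydroborate the C8=C9 alkene at this temperature.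

Step 9
Reactants: 14 (4S,8aR)-6,8a-dimethyl-3-(propan-2-yl)-1,2,4,5,8,8a-hexahydroazulen-4-ol
Product: 15 (1R,4S,5R,6S)-4,5-epoxydauc-8-en-6-ol (epoxide oxygen bridging C4 and C5 on the α face, C6 hydroxyl α)
Conditions: VO(acac)2 (5 mol %), t-BuOOH, CH2Cl2, 0 → 20 °C
Reagents that add atoms: tert-butyl hydroperoxide, CC(C)(C)OO
Why: Hydroxyl-directed epoxidation: the vanadate ester of the C6 alcohol delivers the peroxide oxygen within the complex; allylic 1,3-strain with the cis isopropyl group keeps H-6 in the alkene plane and the hydroxyl on the α face, so oxygen is delivered to the α face of C4=C5 (4S,5R), and the homoallylic C8=C9 alkene reacts far more slowly.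

Step 10
Reactants: 15 (1R,4S,5R,6S)-4,5-epoxydauc-8-en-6-ol
Product: 16 (1R,4S,5S)-4,5-epoxydauc-8-en-6-one (α epoxide)
Conditions: Dess–Martin periodinane, pyridine, CH2Cl2, 0 → 20 °C
Reagents that add atoms: none
Why: Dess–Martin oxidation of a secondary alcohol under buffered, non-basic conditions; the epoxide, the alkene and all stereocentres are untouched (the descriptor at C5 changes only because the priorities change).

Step 11
Reactants: 16 (1R,4S,5S)-4,5-epoxydauc-8-en-6-one
Product: 17 (3S,3aR,8aR)-3-hydroxy-6,8a-dimethyl-3-(propan-2-yl)-2,3,3a,5,8,8a-hexahydroazulen-4(1H)-one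
Conditions: SmI2 (2.5 equiv), THF/MeOH, −90 °C
Reagents that add atoms: none
Why: Reductive opening of an α,β-epoxy ketone by SmI2: two single-electron transfers cleave the C5–O bond and give a samarium enolate with the C4 alkoxide intact; methanol protonates C5 on the α face, because the β face is flanked by the C1 methyl and the isopropyl group and the α-alkoxide of trivalent samarium carries bound methanol, which sets the trans ring fusion at low temperature without retro-aldol or elimination.

Step 12
Reactants: 17 (3S,3aR,8aR)-3-hydroxy-6,8a-dimethyl-3-(propan-2-yl)-2,3,3a,5,8,8a-hexahydroazulen-4(1H)-one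
Product: 18 (3S,3aS,4R,8aR)-6,8a-dimethyl-3-(propan-2-yl)-1,2,3,3a,4,5,8,8a-octahydroazulene-3,4-diol
Conditions: NaBH4, CeCl3·7H2O, MeOH, −78 → −40 °C
Reagents that add atoms: none
Why: Luche-type borohydride reduction under steric approach control: in the trans-fused bicycle the axial C1 methyl and the isopropyl group cover the β face of the C6 carbonyl, so hydride enters from the α face, syn to H-5, and the hydroxyl ends on the β face (6R); the cold, weakly basic medium spares the β-hydroxy ketone.

Step 13
Reactants: 19 4-hydroxybenzoic acid
Product: 21 4-[(tert-butyldimethylsilyl)oxy]benzoic acid, via bis-silyl compound 20 (not isolated)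
Conditions: TBSCl (2.2 equiv), imidazole, DMF, 20 °C; then AcOH/THF/H2O, 20 °C
Reagents that add atoms: tert-butyldimethylsilyl chloride, CC(C)(C)[Si](C)(C)Cl
Why: Silylation of both acidic hydroxyl groups followed by selective hydrolysis of the labile silyl ester; the aryl silyl ether survives mild aqueous acid.

Step 14
Reactants: 18 (3S,3aS,4R,8aR)-6,8a-dimethyl-3-(propan-2-yl)-1,2,3,3a,4,5,8,8a-octahydroazulene-3,4-diol; 21 4-[(tert-butyldimethylsilyl)oxy]benzoic acid
Product: 22 (3S,3aS,4R,8aR)-3-hydroxy-6,8a-dimethyl-3-(propan-2-yl)-1,2,3,3a,4,5,8,8a-octahydroazulen-4-yl 4-[(tert-butyldimethylsilyl)oxy]benzoate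
Conditions: DCC, DMAP, CH2Cl2, 20 → 40 °C
Reagents that add atoms: none
Why: Steglich esterification: DMAP carries the acyl group from the O-acylisourea to the secondary C6 hydroxyl, the tertiary C4 hydroxyl does not react, and C6 keeps its configuration because its C–O bond is not broken.

Step 15
Reactants: 22 (3S,3aS,4R,8aR)-3-hydroxy-6,8a-dimethyl-3-(propan-2-yl)-1,2,3,3a,4,5,8,8a-octahydroazulen-4-yl 4-[(tert-butyldimethylsilyl)oxy]benzoate
Product: 23 (3S,3aS,4R,8aR)-3-hydroxy-6,8a-dimethyl-3-(propan-2-yl)-1,2,3,3a,4,5,8,8a-octahydroazulen-4-yl 4-hydroxybenzoate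
Conditions: Bu4NF, AcOH, THF, 0 °C
Reagents that add atoms: none
Why: Fluoride cleavage of an aryl silyl ether; buffering with acetic acid keeps the medium near neutral, so the benzoate, the tertiary alcohol and the alkene are untouched.

## Compound list

1 | 2,5-dimethylanisole | COc1cc(C)ccc1C | starting material
2 | 1-methoxy-2,5-dimethylcyclohexa-1,4-diene | COC1=C(C)CC=C(C)C1 | intermediate
3 | bromoform | BrC(Br)Br | starting material
4 | 7,7-dibromo-1-methoxy-3,6-dimethylbicyclo[4.1.0]hept-3-ene (racemic, cis-fused) | COC12CC(C)=CCC1(C)C2(Br)Br | intermediate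
5 | 2-bromo-3,6-dimethylcyclohepta-2,5-dien-1-one | CC1=CCC(C)=C(Br)C(=O)C1 | intermediate
6 | 3,6-dimethylcyclohepta-2,5-dien-1-one | CC1=CCC(C)=CC(=O)C1 | intermediate
7 | isobutyryl chloride | CC(C)C(=O)Cl | starting material
8 | 1-chloro-4-methylpentan-3-one | CC(C)C(=O)CCCl | intermediate
9 | 2-(2-chloroethyl)-5,5-dimethyl-2-(propan-2-yl)-1,3-dioxane | CC(C)C1(CCCl)OCC(C)(C)CO1 | intermediate
10 | chloro{2-[5,5-dimethyl-2-(propan-2-yl)-1,3-dioxan-2-yl]ethyl}magnesium | CC(C)C1(CC[Mg]Cl)OCC(C)(C)CO1 | intermediate
11 | (6R)-6-{2-[5,5-dimethyl-2-(propan-2-yl)-1,3-dioxan-2-yl]ethyl}-3,6-dimethylcyclohept-3-en-1-one | CC1=CC[C@@](C)(CCC2(C(C)C)OCC(C)(C)CO2)CC(=O)C1 | intermediate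
12 | (6R)-3,6-dimethyl-6-(4-methyl-3-oxopentyl)cyclohept-3-en-1-one | CC1=CC[C@@](C)(CCC(=O)C(C)C)CC(=O)C1 | intermediate
13 | (8aR)-6,8a-dimethyl-3-(propan-2-yl)-2,5,8,8a-tetrahydroazulen-4(1H)-one [(1R)-dauca-4,8-dien-6-one] | CC1=CC[C@@]2(C)CCC(C(C)C)=C2C(=O)C1 | intermediate
14 | (4S,8aR)-6,8a-dimethyl-3-(propan-2-yl)-1,2,4,5,8,8a-hexahydroazulen-4-ol [(1R,6S)-dauca-4,8-dien-6-ol] | CC1=CC[C@@]2(C)CCC(C(C)C)=C2[C@@H](O)C1 | intermediate
15 | (1R,4S,5R,6S)-4,5-epoxydauc-8-en-6-ol (α epoxide, α hydroxyl) | CC1=CC[C@@]2(C)CC[C@@]3(C(C)C)O[C@@]23[C@@H](O)C1 | intermediate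
16 | (1R,4S,5S)-4,5-epoxydauc-8-en-6-one (α epoxide) | CC1=CC[C@@]2(C)CC[C@@]3(C(C)C)O[C@@]23C(=O)C1 | intermediate
17 | (3S,3aR,8aR)-3-hydroxy-6,8a-dimethyl-3-(propan-2-yl)-2,3,3a,5,8,8a-hexahydroazulen-4(1H)-one | CC1=CC[C@@]2(C)CC[C@](O)(C(C)C)[C@@H]2C(=O)C1 | intermediate
18 | (3S,3aS,4R,8aR)-6,8a-dimethyl-3-(propan-2-yl)-1,2,3,3a,4,5,8,8a-octahydroazulene-3,4-diol | CC1=CC[C@@]2(C)CC[C@](O)(C(C)C)[C@@H]2[C@H](O)C1 | intermediate
19 | 4-hydroxybenzoic acid | O=C(O)c1ccc(O)cc1 | starting material
20 | tert-butyldimethylsilyl 4-[(tert-butyldimethylsilyl)oxy]benzoate | CC(C)(C)[Si](C)(C)OC(=O)c1ccc(O[Si](C)(C)C(C)(C)C)cc1 | intermediate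
21 | 4-[(tert-butyldimethylsilyl)oxy]benzoic acid | CC(C)(C)[Si](C)(C)Oc1ccc(C(=O)O)cc1 | intermediate
22 | (3S,3aS,4R,8aR)-3-hydroxy-6,8a-dimethyl-3-(propan-2-yl)-1,2,3,3a,4,5,8,8a-octahydroazulen-4-yl 4-[(tert-butyldimethylsilyl)oxy]benzoate | CC1=CC[C@@]2(C)CC[C@](O)(C(C)C)[C@@H]2[C@H](OC(=O)c2ccc(O[Si](C)(C)C(C)(C)C)cc2)C1 | intermediate
23 | (3S,3aS,4R,8aR)-3-hydroxy-6,8a-dimethyl-3-(propan-2-yl)-1,2,3,3a,4,5,8,8a-octahydroazulen-4-yl 4-hydroxybenzoate | CC1=CC[C@@]2(C)CC[C@](O)(C(C)C)[C@@H]2[C@H](OC(=O)c2ccc(O)cc2)C1 | target

## Step count and least certain steps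

Total step count: 15. Longest linear sequence: 12 steps (steps 1, 2, 3, 6, 7, 8, 9, 10, 11, 12, 14, 15).

**Step 2 (key step).** The most likely failures are loss of HBr from the product through its enol with aromatisation of the ring, migration of the skipped alkenes into conjugation under the nitric acid set free, and carbene addition to both alkenes. The fallback sets out from 2 and makes 4 as before. The crude 4 is warmed in methanol over K2CO3, so that the oxocarbenium ion is captured by methanol and gives the non-enolisable ketal 5-bromo-6,6-dimethoxy-1,4-dimethylcyclohepta-1,4-diene F1. Bromine–lithium exchange with t-BuLi in THF at −78 °C and a methanol quench give 6,6-dimethoxy-1,4-dimethylcyclohepta-1,4-diene F2. Mild hydrolysis (oxalic acid on wet silica) releases 6, where the route is rejoined; step 3 is bypassed as well.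

**Step 3.** Conjugate reduction of the enone by the tin hydride, or alkene migration on the metal, may compete with C–Br cleavage. The fallback sets out from 5. 1,2-Reduction (NaBH4, CeCl3·7H2O, MeOH) gives 2-bromo-3,6-dimethylcyclohepta-2,5-dien-1-ol F3. Exchange with t-BuLi (3 equiv, THF, −78 °C) and a methanol quench give 3,6-dimethylcyclohepta-2,5-dien-1-ol F4. Oxidation with MnO2 in CH2Cl2 returns to 6.

**Step 6.** Enantioselection may be poor on this dienone (THF carried in with the Grignard reagent, a seven-membered ring), and deprotonation of the acidic dienone may compete with addition. The fallback sets out from 6 and 10 and gives up asymmetric catalysis at C1. Racemic addition with CuBr·SMe2 and Me3SiCl in THF gives the racemic keto ketal F5. The conditions of step 7 give, through the racemic diketone F6, the racemic dienone F7. Reduction of F7 under the conditions of step 8 is reagent-controlled at C6 and so turns the two enantiomers into diastereomers: 14 and its (4S,8aS)-isomer F8, which are separated by chromatography. The route is rejoined at 14 at the cost of half the material.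

**Step 7.** The C8=C9 alkene may migrate into conjugation through the C7 dienolate during the basic condensation, or dehydration may stall. The fallback sets out from 6 and 10 and uses the regiodefined enolate of the conjugate addition. The reaction of step 6 is quenched with Me3SiCl to give the silyl enol ether (R)-trimethyl{[6-{2-[5,5-dimethyl-2-(propan-2-yl)-1,3-dioxan-2-yl]ethyl}-3,6-dimethylcyclohepta-1,3-dien-1-yl]oxy}silane F9. TiCl4 in CH2Cl2 at −78 °C opens the ketal and closes C4–C5 by an intramolecular Mukaiyama aldol reaction, giving the β-alkoxy ketone (8aR)-3-(3-hydroxy-2,2-dimethylpropoxy)-6,8a-dimethyl-3-(propan-2-yl)-2,3,3a,5,8,8a-hexahydroazulen-4(1H)-one F10. Brief treatment with DBU eliminates the alkoxy group and returns to 13.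

**Step 9.** Delivery of oxygen to the hindered tetrasubstituted alkene may be slow, so that oxidation of the carbinol to the enone or epoxidation at C8=C9 takes over. The fallback sets out from 13 and uses Weitz–Scheffer epoxidation (H2O2, NaOH, MeOH, 0 °C), which touches only the enone and gives 16 directly. It leaves the choice of face to the substrate and makes no new compound.

## Further compounds

F1 | step 2 | 5-bromo-6,6-dimethoxy-1,4-dimethylcyclohepta-1,4-diene | COC1(OC)CC(C)=CCC(C)=C1Br
F2 | step 2 | 6,6-dimethoxy-1,4-dimethylcyclohepta-1,4-diene | COC1(OC)CC(C)=CCC(C)=C1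
F3 | step 3 | 2-bromo-3,6-dimethylcyclohepta-2,5-dien-1-ol (racemic) | CC1=CCC(C)=C(Br)C(O)C1
F4 | step 3 | 3,6-dimethylcyclohepta-2,5-dien-1-ol (racemic) | CC1=CCC(C)=CC(O)C1
F5 | step 6 | racemic 6-{2-[5,5-dimethyl-2-(propan-2-yl)-1,3-dioxan-2-yl]ethyl}-3,6-dimethylcyclohept-3-en-1-one | CC1=CCC(C)(CCC2(C(C)C)OCC(C)(C)CO2)CC(=O)C1
F6 | step 6 | racemic 3,6-dimethyl-6-(4-methyl-3-oxopentyl)cyclohept-3-en-1-one | CC1=CCC(C)(CCC(=O)C(C)C)CC(=O)C1
F7 | step 6 | racemic 6,8a-dimethyl-3-(propan-2-yl)-2,5,8,8a-tetrahydroazulen-4(1H)-one | CC1=CCC2(C)CCC(C(C)C)=C2C(=O)C1
F8 | step 6 | (4S,8aS)-6,8a-dimethyl-3-(propan-2-yl)-1,2,4,5,8,8a-hexahydroazulen-4-ol | CC1=CC[C@]2(C)CCC(C(C)C)=C2[C@@H](O)C1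
F9 | step 7 | (R)-trimethyl{[6-{2-[5,5-dimethyl-2-(propan-2-yl)-1,3-dioxan-2-yl]ethyl}-3,6-dimethylcyclohepta-1,3-dien-1-yl]oxy}silane | CC1=CC[C@@](C)(CCC2(C(C)C)OCC(C)(C)CO2)C=C(O[Si](C)(C)C)C1
F10 | step 7 | (8aR)-3-(3-hydroxy-2,2-dimethylpropoxy)-6,8a-dimethyl-3-(propan-2-yl)-2,3,3a,5,8,8a-hexahydroazulen-4(1H)-one (mixture at C3 and C3a) | CC1=CC[C@@]2(C)CCC(OCC(C)(C)CO)(C(C)C)C2C(=O)C1
F0 | step 9 | none | none
A1 | alternative 1 | (R)-tert-butyl{2-[1-methyl-3-(propan-2-yl)cyclopent-2-en-1-yl]ethoxy}dimethylsilane | CC(C)(C)[Si](C)(C)OCC[C@@]1(C)CCC(C(C)C)=C1
A2 | alternative 1 | (5S)-7-[(tert-butyldimethylsilyl)oxy]-2,5-dimethylheptan-3-one | CC(C)(C)[Si](C)(C)OCC[C@@H](C)CCC(=O)C(C)C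
A3 | alternative 1 | (S)-citronellol | OCC[C@@H](C)CCC=C(C)C
A4 | alternative 2 | (S)-2-(bromomethyl)-2-methylcyclopentan-1-one | BrC[C@@]1(C)CCCC1=O
A5 | alternative 2 | 1-(prop-1-en-2-yl)cyclobutan-1-ol | CC(=C)C1(O)CCC1
A6 | alternative 3 | 6-pivaloyloxy-4-(triethylsilyloxy)dauca-5,7-diene, C1 and C4 arranged as in the target | CC1=CC(OC(=O)C(C)(C)C)=C2[C@@](O[Si](CC)(CC)CC)(C(C)C)CC[C@]2(C)CC1
A7 | alternative 3 | (6S)-2,9-dimethyl-6-(propan-2-yl)-6-[(triethylsilyl)oxy]deca-1,9-dien-4-yn-3-yl pivalate | C=C(C)C(OC(=O)C(C)(C)C)C#C[C@@](O[Si](CC)(CC)CC)(C(C)C)CCC(C)=C
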